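**Plan**

- Retrosynthesis: the C5=C6 double bond and the tertiary hydroxyl are taken back to a saturated ketone carrying a methallyl group. The C5–CH2 bond (enolate alkylation) and the C6–CH2 bond (radical conjugate addition) are then cut, which separates chroman iodide 21 from hydrindenone 11.
- In the bicyclic ketone the cyclopentane shares the C3a–C7a bond with the six-membered ring. Both carbons are quaternary and C3a is α to the C4 carbonyl, so the C3–C3a bond is cut to a cyclohexanone enolate with a 3-iodopropyl arm on C7a. The C3a–CH3 and C7a–CH2 bonds lead back to 3-methylcyclohexenone.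
- Forward order: conjugate addition, methylation, iodide, cyclopentane closure, desaturation; in parallel the pyran ring of the chroman is closed by aryl C–O coupling; then Giese union, methallylation, hydration and a final desaturation.
- Stereochemistry: C7a comes from a copper-catalysed asymmetric conjugate addition, C3a is relayed from C7a by the enforced cis ring closure, and chroman C2 comes from (S)-2-methylglycidol and is never touched afterwards.

Key step: step 4

Assumption: the phosphoramidite antipode in step 1 is the one that gives the (R) centre of 4 (both antipodes are sold); hydrindane numbering (C1–C3, C3a, C4 carbonyl, C5, C6, C7, C7a) is used for all bicyclic compounds.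

**Route**

Step 1
Reactants: 1 allyl tert-butyldimethylsilyl ether; 2 3-methylcyclohex-2-en-1-one
Product: 4 tert-butyldimethyl{3-[(1R)-1-methyl-3-(trimethylsilyloxy)cyclohex-2-en-1-yl]propoxy}silane, via alkylzirconocene chloride 3 (not isolated)
Conditions: Cp2Zr(H)Cl, CH2Cl2, rt; then 2, CuCl/AgNTf2 (10 mol%), binaphthol-derived bis(1-phenylethyl)amine phosphoramidite (10 mol%), TMSCl, Et2O, rt; non-aqueous work-up (pentane, Celite), crude 4 used directly
Reagents that add atoms: chlorotrimethylsilane, C[Si](C)(C)Cl
Why: Hydrozirconation places zirconium on the terminal carbon and the chiral Cu(I)–phosphoramidite catalyst transfers the alkyl group to C3 of the enone (catalytic asymmetric conjugate addition of an alkylzirconium), the ligand setting the quaternary centre as (R) while TMSCl captures the enolate regiospecifically as the C1=C2 silyl enol ether.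

Step 2
Reactants: 4 silyl enol ether
Product: 7 (2RS,3R)-3-(3-hydroxypropyl)-2,3-dimethylcyclohexan-1-one, via lithium enolate 5 (not isolated), via silyl ether ketone 6 (not isolated)
Conditions: MeLi, THF, 0 °C; MeI, −78 → 0 °C; then 1 M aq. HCl, THF, rt
Reagents that add atoms: iodomethane, CI
Why: Methyllithium cleaves the Si–O bond of the enol ether to the regiodefined lithium enolate, which is C-methylated at C2 before it can equilibrate (regiospecific enolate alkylation), and the acidic work-up hydrolyses the primary TBS ether; C2 forms as an epimer mixture that is made planar again in step 4.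

Step 3
Reactants: 7 hydroxy ketone
Product: 8 (2RS,3R)-3-(3-iodopropyl)-2,3-dimethylcyclohexan-1-one
Conditions: I2, PPh3, imidazole, CH2Cl2, 0 °C → rt
Reagents that add atoms: iodine, II
Why: Iodophosphonium activation of the primary alcohol and SN2 displacement by iodide (Appel-type iodination) leave the ketone and the quaternary centre untouched.

Step 4
Reactants: 8 iodo ketone
Product: 10 (3aS,7aS)-3a,7a-dimethyloctahydro-4H-inden-4-one (cis-fused), via potassium enolate 9 (not isolated)
Conditions: KOt-Bu, t-BuOH/THF (0.02 M), 0 °C → rt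
Reagents that add atoms: none
Why: tert-Butoxide in tert-butanol deprotonates 8 reversibly, and of the two enolates only the tetrasubstituted C1=C2 enolate 9 has the iodide within reach, so it closes the cyclopentane by intramolecular SN2 C-alkylation, the closest known reaction type being the base-mediated cycloalkylation of ω-halo ketones to cis-fused bicyclic ketones with vicinal quaternary carbons. The ring closes in the 5-(enolexo)-exo-tet mode, the CH2–I carbon being attacked in line with the C–I bond while the enolate double bond stays outside the new ring. The new quaternary centre C3a is controlled by C7a: the three-carbon arm starts on one face of the six-membered ring and can reach the enolate carbon only on that face, so the ring fusion must be cis and the centre set in step 1 translates into (3aS,7aS). The step needs regioselectivity between the two enolates and C- over O-alkylation; attack from the other α-carbon would require a seven-membered transition state to a bridged bicyclo[3.2.2] ketone and O-alkylation would give a seven-membered enol ether, so the equilibrating conditions should funnel the material through 9. Both C2 epimers of 8 converge because C2 is planar in 9, and the product keeps a single enolisable position (C5) for the later steps.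

Step 5
Reactants: 10 hydrindanone
Product: 11 (3aS,7aS)-3a,7a-dimethyl-1,2,3,3a,7,7a-hexahydro-4H-inden-4-one
Conditions: IBX, DMSO/PhF, 70 °C
Reagents that add atoms: none
Why: IBX dehydrogenates the ketone through its enol (IBX desaturation), and because C3a and C7a are quaternary only the C5–C6 bond can be desaturated and no over-oxidation to a dienone is possible.

Step 6
Reactants: 12 (S)-2-methylglycidol
Product: 14 (2R)-2-[(benzyloxy)methyl]-2-methyloxirane, via sodium alkoxide 13 (not isolated)
Conditions: NaH, BnBr, n-Bu4NI (cat.), THF, 0 °C → rt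
Reagents that add atoms: benzyl bromide, BrCc1ccccc1
Why: Williamson etherification of the primary alkoxide; a Payne rearrangement of 13 would be degenerate for this glycidol and return the same enantiomer, so the centre is preserved (the descriptor changes from S to R only through the CIP priorities).

Step 7
Reactants: 15 2-bromo-5-methoxy-1,3-dimethylbenzene
Product: 16 2-bromo-1-(bromomethyl)-5-methoxy-3-methylbenzene
Conditions: NBS (1 equiv), AIBN (cat.), PhCF3, 85 °C
Reagents that add atoms: N-bromosuccinimide, O=C1CCC(=O)N1Br
Why: Radical-chain Wohl–Ziegler bromination functionalises one of the two equivalent benzylic methyl groups, the non-polar medium disfavouring ionic bromination of the ring.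

Step 8
Reactants: 16 benzylic bromide; 14 benzyl glycidyl ether
Product: 18 (2R)-1-(benzyloxy)-4-(2-bromo-5-methoxy-3-methylphenyl)-2-methylbutan-2-ol, via Grignard reagent 17 (not isolated)
Conditions: Mg, Et2O, 0 °C; then 14, CuI (10 mol%), THF, −30 → 0 °C; aq. NH4Cl
Reagents that add atoms: none
Why: Magnesium inserts into the benzylic C–Br bond far faster than into the aryl C–Br bond, and the copper-catalysed Grignard opening of the 2,2-disubstituted epoxide occurs at its CH2 terminus, so the oxygen-bearing stereocentre is not touched.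

Step 9
Reactants: 18 bromoaryl tertiary alcohol
Product: 19 (2R)-2-[(benzyloxy)methyl]-6-methoxy-2,8-dimethyl-3,4-dihydro-2H-chromene
Conditions: Pd(OAc)2 (5 mol%), 2-(di-tert-butylphosphino)-1,1′-binaphthyl, Cs2CO3, toluene, 80 °C
Reagents that add atoms: none
Why: Palladium-catalysed intramolecular C–O coupling (Buchwald–Hartwig etherification) of the tertiary alkoxide, which has no hydrogen on the carbinol carbon to lose, closes the six-membered pyran ring with retention at C2 because the carbinol C–O bond is never broken.

Step 10
Reactants: 19 benzyl ether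
Product: 20 [(2R)-6-methoxy-2,8-dimethyl-3,4-dihydro-2H-chromen-2-yl]methanol
Conditions: H2 (1 atm), Pd/C, EtOAc, rt
Reagents that add atoms: none
Why: Hydrogenolysis cleaves the benzyl ether while the aryl methyl ether and the chroman C–O bonds, neither of which is a benzylic C–O bond, remain.

Step 11
Reactants: 20 chromanylmethanol
Product: 21 (2R)-2-(iodomethyl)-6-methoxy-2,8-dimethyl-3,4-dihydro-2H-chromene
Conditions: I2, PPh3, imidazole, toluene, 90 °C
Reagents that add atoms: iodine, II
Why: Garegg–Samuelsson iodination, heated because the alkoxyphosphonium is of the neopentyl type; the adjacent fully substituted C2 cannot epimerise.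

Step 12
Reactants: 11 hydrindenone (1.5 equiv); 21 chromanylmethyl iodide
Product: 22 (3aS,7aS)-6-{[(2R)-6-methoxy-2,8-dimethyl-3,4-dihydro-2H-chromen-2-yl]methyl}-3a,7a-dimethyloctahydro-4H-inden-4-one (C6 epimers)
Conditions: (TMS)3SiH, Et3B (cat.)/air, toluene, rt
Reagents that add atoms: none
Why: The silyl radical abstracts iodine from 21, the nucleophilic primary radical adds to the unsubstituted β-carbon C6 of the enone and the α-keto radical is reduced by the silane (Giese reaction); C6 forms as an epimer mixture that is erased when C5=C6 is installed in step 15, and chroman C2 is not involved.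

Step 13
Reactants: 22 ketone; 23 3-bromo-2-methylprop-1-ene
Product: 25 (3aS,7aS)-6-{[(2R)-6-methoxy-2,8-dimethyl-3,4-dihydro-2H-chromen-2-yl]methyl}-3a,7a-dimethyl-5-(2-methylprop-2-en-1-yl)octahydro-4H-inden-4-one (C5/C6 epimers), via lithium enolate 24 (not isolated)
Conditions: LDA, THF, −78 °C; 23, DMPU, −78 → 0 °C
Reagents that add atoms: none
Why: C5 is the only α-carbon bearing hydrogen because C3a is quaternary, so LDA gives a single enolate that is alkylated by the allylic bromide (kinetic enolate alkylation); the C5 configuration is irrelevant.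

Step 14
Reactants: 25 methallyl ketone
Product: 26 (3aS,7aS)-5-(2-hydroxy-2-methylpropyl)-6-{[(2R)-6-methoxy-2,8-dimethyl-3,4-dihydro-2H-chromen-2-yl]methyl}-3a,7a-dimethyloctahydro-4H-inden-4-one (C5/C6 epimers)
Conditions: Co(acac)2 (cat.), PhSiH3, O2 (1 atm), THF/i-PrOH, rt; aq. Na2S2O3
Reagents that add atoms: dioxygen, O=O
Why: Cobalt-hydride hydrogen-atom transfer to the 1,1-disubstituted alkene gives the tertiary radical, which is trapped by O2 and reduced to the tertiary alcohol (Mukaiyama hydration, Markovnikov), the saturated ketone and the aryl ether being inert; hydrating before the last step removes the allylic hydrogens that could otherwise divert the elimination.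

Step 15
Reactants: 26 hydroxy ketone
Product: 29 (3aS,7aS)-5-(2-hydroxy-2-methylpropyl)-6-{[(2R)-6-methoxy-2,8-dimethyl-3,4-dihydro-2H-chromen-2-yl]methyl}-3a,7a-dimethyl-1,2,3,3a,7,7a-hexahydro-4H-inden-4-one, via dilithium alkoxide enolate 27 (not isolated), via selenide 28 (not isolated)
Conditions: LDA (2.5 equiv), THF, −78 → 0 °C; PhSeBr, −78 °C; then 30% H2O2, pyridine, CH2Cl2, 0 °C → rt
Reagents that add atoms: none
Why: With C5 as the only enolisable carbon the dianion is selenenylated there from the face opposite the C6 substituent, which places selenium cis to H-6, and oxidation triggers selenoxide syn-elimination towards C6 to give the tetrasubstituted enone without affecting C3a, C7a or chroman C2.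

**Compound list**

1 | allyl tert-butyldimethylsilyl ether | C=CCO[Si](C)(C)C(C)(C)C | starting material
2 | 3-methylcyclohex-2-en-1-one | CC1=CC(=O)CCC1 | starting material
3 | chlorobis(cyclopentadienyl)[3-(tert-butyldimethylsilyloxy)propyl]zirconium | CC(C)(C)[Si](C)(C)OCCC[Zr](Cl)(C1C=CC=C1)C1C=CC=C1 | intermediate
4 | tert-butyldimethyl{3-[(1R)-1-methyl-3-(trimethylsilyloxy)cyclohex-2-en-1-yl]propoxy}silane | C1CC(O[Si](C)(C)C)=C[C@@](C)(CCCO[Si](C)(C)C(C)(C)C)C1 | intermediate
5 | lithium (3R)-3-[3-(tert-butyldimethylsilyloxy)propyl]-3-methylcyclohex-1-en-1-olate | C1CC(O[Li])=C[C@@](C)(CCCO[Si](C)(C)C(C)(C)C)C1 | intermediate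
6 | (2RS,3R)-3-[3-(tert-butyldimethylsilyloxy)propyl]-2,3-dimethylcyclohexan-1-one | C1CC(=O)C(C)[C@@](C)(CCCO[Si](C)(C)C(C)(C)C)C1 | intermediate
7 | (2RS,3R)-3-(3-hydroxypropyl)-2,3-dimethylcyclohexan-1-one | C1CC(=O)C(C)[C@@](C)(CCCO)C1 | intermediate
8 | (2RS,3R)-3-(3-iodopropyl)-2,3-dimethylcyclohexan-1-one | C1CC(=O)C(C)[C@@](C)(CCCI)C1 | intermediate
9 | potassium (3R)-3-(3-iodopropyl)-2,3-dimethylcyclohex-1-en-1-olate | C1CC(O[K])=C(C)[C@@](C)(CCCI)C1 | intermediate
10 | (3aS,7aS)-3a,7a-dimethyloctahydro-4H-inden-4-one, cis-fused | C1CC(=O)[C@@]2(C)CCC[C@@]2(C)C1 | intermediate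
11 | (3aS,7aS)-3a,7a-dimethyl-1,2,3,3a,7,7a-hexahydro-4H-inden-4-one | C1=CC(=O)[C@@]2(C)CCC[C@@]2(C)C1 | intermediate
12 | [(2S)-2-methyloxiran-2-yl]methanol, (S)-2-methylglycidol | C1[C@](C)(CO)O1 | starting material
13 | sodium [(2S)-2-methyloxiran-2-yl]methanolate | C1[C@](C)(CO[Na])O1 | intermediate
14 | (2R)-2-[(benzyloxy)methyl]-2-methyloxirane | C1[C@](C)(COCc2ccccc2)O1 | intermediate
15 | 2-bromo-5-methoxy-1,3-dimethylbenzene | COc1cc(C)c(Br)c(C)c1 | starting material
16 | 2-bromo-1-(bromomethyl)-5-methoxy-3-methylbenzene | COc1cc(C)c(Br)c(CBr)c1 | intermediate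
17 | (2-bromo-5-methoxy-3-methylbenzyl)magnesium bromide | COc1cc(C)c(Br)c(C[Mg]Br)c1 | intermediate
18 | (2R)-1-(benzyloxy)-4-(2-bromo-5-methoxy-3-methylphenyl)-2-methylbutan-2-ol | COc1cc(C)c(Br)c(c1)CC[C@](C)(COCc1ccccc1)O | intermediate
19 | (2R)-2-[(benzyloxy)methyl]-6-methoxy-2,8-dimethyl-3,4-dihydro-2H-chromene | COc1cc(C)c2c(c1)CC[C@](C)(COCc1ccccc1)O2 | intermediate
20 | [(2R)-6-methoxy-2,8-dimethyl-3,4-dihydro-2H-chromen-2-yl]methanol | COc1cc(C)c2c(c1)CC[C@](C)(CO)O2 | intermediate
21 | (2R)-2-(iodomethyl)-6-methoxy-2,8-dimethyl-3,4-dihydro-2H-chromene | COc1cc(C)c2c(c1)CC[C@](C)(CI)O2 | intermediate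
22 | (3aS,7aS)-6-{[(2R)-6-methoxy-2,8-dimethyl-3,4-dihydro-2H-chromen-2-yl]methyl}-3a,7a-dimethyloctahydro-4H-inden-4-one, C6 epimers | COc1cc(C)c2c(c1)CC[C@](C)(CC1CC(=O)[C@@]3(C)CCC[C@@]3(C)C1)O2 | intermediate
23 | 3-bromo-2-methylprop-1-ene | CC(=C)CBr | starting material
24 | lithium C4=C5 enolate of 22 | COc1cc(C)c2c(c1)CC[C@](C)(CC1C=C(O[Li])[C@@]3(C)CCC[C@@]3(C)C1)O2 | intermediate
25 | (3aS,7aS)-6-{[(2R)-6-methoxy-2,8-dimethyl-3,4-dihydro-2H-chromen-2-yl]methyl}-3a,7a-dimethyl-5-(2-methylprop-2-en-1-yl)octahydro-4H-inden-4-one, C5/C6 epimers | COc1cc(C)c2c(c1)CC[C@](C)(CC1C(CC(C)=C)C(=O)[C@@]3(C)CCC[C@@]3(C)C1)O2 | intermediate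
26 | (3aS,7aS)-5-(2-hydroxy-2-methylpropyl)-6-{[(2R)-6-methoxy-2,8-dimethyl-3,4-dihydro-2H-chromen-2-yl]methyl}-3a,7a-dimethyloctahydro-4H-inden-4-one, C5/C6 epimers | COc1cc(C)c2c(c1)CC[C@](C)(CC1C(CC(C)(C)O)C(=O)[C@@]3(C)CCC[C@@]3(C)C1)O2 | intermediate
27 | dilithium alkoxide C4=C5 enolate of 26 | COc1cc(C)c2c(c1)CC[C@](C)(CC1C(CC(C)(C)O[Li])=C(O[Li])[C@@]3(C)CCC[C@@]3(C)C1)O2 | intermediate
28 | 5-(phenylselanyl) derivative of 26 | COc1cc(C)c2c(c1)CC[C@](C)(CC1C(CC(C)(C)O)([Se]c4ccccc4)C(=O)[C@@]3(C)CCC[C@@]3(C)C1)O2 | intermediate
29 | (3aS,7aS)-5-(2-hydroxy-2-methylpropyl)-6-{[(2R)-6-methoxy-2,8-dimethyl-3,4-dihydro-2H-chromen-2-yl]methyl}-3a,7a-dimethyl-1,2,3,3a,7,7a-hexahydro-4H-inden-4-one | COc1cc(C)c2c(c1)CC[C@](C)(CC1=C(CC(C)(C)O)C(=O)[C@@]3(C)CCC[C@@]3(C)C1)O2 | target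

**Step count and risks**

Total: 15 steps. Longest linear sequence: 9 steps (steps 1–5 and 12–15; the chroman branch through steps 7–11 and 12–15 is equally long).

Steps most likely to fail:

Step 1. Zirconium may walk along the chain to the carbon next to oxygen and lose silyloxide, the facial selectivity at the new quaternary carbon may be insufficient, or the silyl enol ether may hydrolyse during isolation. The three-carbon arm would then be delivered from magnesium instead. Setting out from 2, [3-(tert-butyldimethylsilyloxy)propyl]magnesium bromide F1 (from commercial (3-bromopropoxy)(tert-butyl)dimethylsilane and Mg) would be added under Cu(OTf)2/chiral N-heterocyclic carbene catalysis in Et2O at 0 °C. This should give the bromomagnesium enolate F2, which would be silylated in the same flask with TMSCl/Et3N/HMPA; the route is rejoined at 4.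

Step 12. The primary radical may be reduced by the silane before it adds to the enone, or the β-aryloxy radical may open the pyran ring by β-scission of the C2–O bond. The union would then be run without a hydrogen donor, as a nickel-catalysed reductive conjugate addition. Setting out from 21 and 11, NiCl2·glyme/neocuproine, Mn and Et3SiCl in DMF should give the triethylsilyl enol ether F3. MeLi would convert it into lithium enolate 24, where the route is rejoined (step 13 then needs no LDA).

Step 15. The selenoxide may eliminate in the exocyclic direction, the hindered tertiary α-CH may resist enolisation, or selenium may enter cis to the C6 substituent and leave no syn hydrogen at C6. The double bond would then be introduced before the side chain, where its position is unambiguous. Setting out from 22, its enolate 24 would be treated with N-tert-butylbenzenesulfinimidoyl chloride at −78 °C to give the β-substituted enone F4. γ-Deprotonation with KHMDS and α-alkylation of the extended dienolate with 23 should give the deconjugated methallyl ketone F5. DBU would move the double bond back into conjugation to give the methallyl enone F6, and Mukaiyama hydration of its 1,1-disubstituted alkene (Co(acac)2, PhSiH3, O2) would give 29.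

Further compounds
F1 | step 1 | [3-(tert-butyldimethylsilyloxy)propyl]magnesium bromide | CC(C)(C)[Si](C)(C)OCCC[Mg]Br
F2 | step 1 | bromomagnesium (3R)-3-[3-(tert-butyldimethylsilyloxy)propyl]-3-methylcyclohex-1-en-1-olate | C1CC(O[Mg]Br)=C[C@@](C)(CCCO[Si](C)(C)C(C)(C)C)C1
F3 | step 12 | triethylsilyl C4=C5 enol ether of 22 | COc1cc(C)c2c(c1)CC[C@](C)(CC1C=C(O[Si](CC)(CC)CC)[C@@]3(C)CCC[C@@]3(C)C1)O2
F4 | step 15 | (3aS,7aS)-6-{[(2R)-6-methoxy-2,8-dimethyl-3,4-dihydro-2H-chromen-2-yl]methyl}-3a,7a-dimethyl-1,2,3,3a,7,7a-hexahydro-4H-inden-4-one | COc1cc(C)c2c(c1)CC[C@](C)(CC1=CC(=O)[C@@]3(C)CCC[C@@]3(C)C1)O2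
F5 | step 15 | (3aS,7aS)-6-{[(2R)-6-methoxy-2,8-dimethyl-3,4-dihydro-2H-chromen-2-yl]methyl}-3a,7a-dimethyl-5-(2-methylprop-2-en-1-yl)-1,2,3,3a,5,7a-hexahydro-4H-inden-4-one | COc1cc(C)c2c(c1)CC[C@](C)(CC=1C(CC(C)=C)C(=O)[C@@]3(C)CCC[C@@]3(C)C=1)O2
F6 | step 15 | (3aS,7aS)-6-{[(2R)-6-methoxy-2,8-dimethyl-3,4-dihydro-2H-chromen-2-yl]methyl}-3a,7a-dimethyl-5-(2-methylprop-2-en-1-yl)-1,2,3,3a,7,7a-hexahydro-4H-inden-4-one | COc1cc(C)c2c(c1)CC[C@](C)(CC1=C(CC(C)=C)C(=O)[C@@]3(C)CCC[C@@]3(C)C1)O2
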